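At early times the substrate is already nearly used up: the first readings show 0.1% in maple after 0.833 h and 2.0% in birch after 2.00 h, with target already on its plateau.

| flask | substrate | reagent | free catalyst | remark | time |
|---|---|---|---|---|---|
| maple | 0.25 M | 0.525 M | 1 mM | run made earlier |  |
| birch | 1 M | 0.525 M | 1 mM | run made earlier |  |
| cedar | 0.50 M | 0.525 M | 1.5 mM | run made earlier |  |
| flask | 0.50 M | 0.525 M | 1.0 mM |  | 12 h |

- maple (time / h: substrate / %, target / %): 0.833: 0.1, 49.0; 2.50: 0, 48.9; 4.00: 0.7, 50.1; 6.00: 0, 50.3; 10.0: 2.6, 49.9; 12.0: 0.5, 47.6
- birch (time / h: substrate / %, target / %): 2.00: 2.0, 14.6; 4.00: 0.9, 15.4; 6.00: 0, 15.4; 8.00: 0, 13.7; 10.0: 0, 13.4; 12.0: 0, 15.0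
- cedar (time / h: substrate / %, target / %): 2.50: 0.1, 34.7; 5.00: 0, 33.6; 8.00: 0.4, 35.9; 10.0: 0, 33.6; 12.0: 0, 35.3

(standard deviation of a reading: 1 percentage point)

- what was read earlier has a scatter of 1 percentage point, one standard deviation
- a reading or a percentage of target counts all its forms, free or not
- the reaction counts as stopped when no species that holds the substrate changes by six tenths of a point or more over the second half of the time

- the state of affairs at 12 h: stopped, and by what, or still going (all of the substrate has reacted / no working catalyst is left / it is still moving / forward and back rates have come level / the reagent has run out first)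
- share of the substrate used up at 12 h
- target at 12 h, in percent of the substrate charged

I ask which number has to be known well. Time hardly matters, since later target readings wander by about the scatter of 1 percentage point. Reagent cannot be tested, as each run holds 0.525 M, but birch's plateau, c(target) = 0.146 M, stays below that charge. Substrate matters most, so I reckon in concentration, not percent. Maple stands at 0.123 M. I call this the harvest, the c(target) a flask stands at on its plateau. Raising the charge by a factor 4.00 lifts the harvest by a factor of just 1.19.

Catalyst matters too: cedar, with the flask's substrate charge but 1.5 mM of catalyst, harvests 0.173 M, above both. The flask has 1.0 mM, like maple and birch, and its charge lies between theirs. I commit to the upper end, guessing that the harvest levels off as the charge rises, so the flask should stop near 29.2% target with its conversion complete.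

The forecast says all of the substrate has reacted, 100% conversion and 27% target, lower than mine, and it reaches that target by a different step from mine: “Interpolating between maple and birch at 1 mM gives about 0.135 M for 0.5 M substrate”.

The flask gives: all of the substrate has reacted, 100% conversion, 28.8% target.

    reagent + free catalyst → catalyst intermediate A (k = 1.30 /M/s)
    catalyst intermediate A → catalyst intermediate B (k = 0.590 /s)
    substrate + catalyst intermediate B → catalyst intermediate C (k = 37.0 /M/s)
    catalyst intermediate C → catalyst intermediate D (k = 0.0900 /s)
    catalyst intermediate D ⇌ free catalyst + target (K = 0.210 M, k = 0.440 /s)
    free catalyst + target ⇌ idle complex, settled at all times (K = 1.60 /M)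
    2 substrate → self-condensation product (k = 0.00260 /M/s)
    free catalyst → spent catalyst (k = 1.30 × 10⁻⁶ /s)

The flask's harvest is 0.144 M, beside my 0.146 M. The same flask without the conversion of 2 substrate into self-condensation product reaches 100% target against 28.8%, so that step is what takes the missing share. Substrate, the limiting reagent, stands at 0% in the flask while reagent keeps 72%. Carried to the neighbour flask with 2.0 M of substrate, the harvest 0.146 M gives 7.30% target, and that neighbour holds 8.01%.

(The earlier runs and the new flask are simulated with constants of no real substance, noise included.)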